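Start with an easy step: read a run as the fraction of the charge it has left. Every equal stretch of time in a first-order flask multiplies that fraction by the same factor, so call the logarithm of its inverse the reaction number, the Damköhler number. It is the run time divided by the substrate's lifetime, and it puts time on a common footing with catalyst and temperature.

| flask | substrate | gas | free catalyst | temperature | remark | time |
|---|---|---|---|---|---|---|
| beta | 1.3 M | 150 mM (held) | 3.2 mM | 88 °C | run made earlier |  |
| theta | 1.3 M | 150 mM (held) | 4.9 mM | 126 °C | run made earlier |  |
| summer | 1.3 M | 150 mM (held) | 6.5 mM | 110 °C |  | 6.0 min |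
| noon | 1.3 M | 150 mM (held) | 6.5 mM | 140 °C |  | 6.0 min |
| winter | 1.3 M | 150 mM (held) | 6.5 mM | 90 °C |  | 6.0 min |
| spring | 1.3 M | 150 mM (held) | 6.5 mM | 80 °C |  | 6.0 min |
| dawn | 1.3 M | 150 mM (held) | 6.5 mM | 70 °C |  | 6.0 min |

| run | time / min | product / % |
|---|---|---|
| beta | 1.33 | 1.6 |
| beta | 3.00 | 5.3 |
| beta | 6.00 | 6.8 |
| beta | 8.00 | 10.6 |
| beta | 12.0 | 15.6 |
| beta | 20.0 | 25.6 |
| beta | 25.0 | 30.6 |
| theta | 0.417 | 7.4 |
| theta | 0.833 | 14.1 |
| theta | 1.33 | 22.1 |
| theta | 2.00 | 34.2 |
| theta | 2.50 | 38.4 |
| theta | 4.00 | 54.1 |

(readings scatter by 1 percentage point)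

- the numbers in the tables scatter by 1 percentage point (one standard deviation)
- at the start none of the gas is in solution

- the flasks by amount of product, in percent of the substrate charged, highest first, at 6.0 min (summer / noon / winter / spring / dawn)
- the amount of product, in percent of the substrate charged of the flask you put first, at 6.0 min
- the amount of product, in percent of the substrate charged of the flask you put last, at 6.0 min

The beta run ends at a number of 0.365 and the theta run at 0.779. Take the number as proportional to time and to free catalyst, a pseudo-first-order assumption. The beta and theta runs differ in catalyst and in temperature together, so they do not separate the two. On that assumption the rest of the gap between the runs reads as an apparent activation energy of 68.2 kJ mol⁻¹.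

Test the proportion to time inside each run. At 12.0 min the beta number predicts 16.1% against 15.6% read, and at 2.00 min the theta number predicts 32.3% against 34.2% read, a gap of 1.9 percentage points on a scatter of 1 point.

Now scale from the nearest run. Noon gets 3.11, so 95.5% product, but that number is 3.99 times the theta number, the larger of the two read, so noon is the weak point. Dawn gets a reaction number of 0.0541, so 5.26% product. The charges and time match across the flasks asked about, so this reckoning orders them by temperature.

The forecast, close to this reckoning, gives noon > summer > winter > spring > dawn, with 95% and 5.3%, and expects “a monotonic temperature order”.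

The simulation gives noon > summer > winter > spring > dawn, with 64.6% and 4.37%.

    partner + free catalyst → catalyst intermediate A (k = 70.0 L mol⁻¹ s⁻¹, Ea = 40.0 kJ mol⁻¹)
    catalyst intermediate A → catalyst intermediate B (k = 11.0 s⁻¹, Ea = 92.0 kJ mol⁻¹)
    substrate + catalyst intermediate B → catalyst intermediate C (k = 0.370 L mol⁻¹ s⁻¹, Ea = 74.0 kJ mol⁻¹)
    catalyst intermediate C → free catalyst + product (k = 7.40 s⁻¹, Ea = 99.0 kJ mol⁻¹)
    free catalyst → spent catalyst (k = 0.00510 s⁻¹, Ea = 105 kJ mol⁻¹)
    gas ⇌ partner, rate k6*(csat - [partner]) (kL = 0.0580 s⁻¹)
    (constants at 110 °C)

Noon's product reads back to a number of 1.04, not 3.11. Noon made 48.6% by 3.00 min and added 16 points by 6.00 min, while its spent catalyst went from 78.3% to 86.3% of the catalyst charged, against 8.29% in summer at 6.00 min.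

Now read dawn at 10 min: multiplying 0.0541 by the ratio of times gives 0.0901, so 8.62% product. The simulated flask gives 7.28%.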